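The furan-2(5H)-one ring is taken apart at three bonds at once: C4–C1' to the chain, C3–C2 to the carbonyl and O1–C2 of the lactone. The key step exploits the tetrasubstituted C3=C4 alkene. Its C3 methyl, C4 chain and mutually cis C5H2–O1 and C2=O groups map onto but-2-yn-1-ol, an alkyl nucleophile and carbon dioxide. Copper-catalysed anti-carbomagnesiation of the propargylic magnesium alkoxide, carboxylation and acid lactonisation therefore attach the chain and build the ring in one flask. The precursor is a saturated C16 Grignard reagent with a remote (S)-silyloxy group, made from (S)-but-3-yn-2-ol and 1,12-dibromododecane. Its stereocentre comes from the chiral pool and stays a spectator.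

Key step: step 5

Remark on the chemistry: the [C@@H] centre of the target reads as S (OAc > CH2 chain > CH3 > H). This is the spatial arrangement of (S)-but-3-yn-2-ol, which is assumed to be bought in high enantiomeric purity.

Step 1
Reactants: 1 (S)-but-3-yn-2-ol
Product: 2 (S)-3-(tert-butyldimethylsilyloxy)but-1-yne
Conditions: TBSCl, imidazole, CH2Cl2, 0 °C → rt
Reagents that add atoms: tert-butyldimethylsilyl chloride, CC(C)(C)[Si](C)(C)Cl
Why: Imidazole-promoted O-silylation takes place at oxygen only, so the C–O bond and the S configuration are untouched, and the resulting ether withstands n-BuLi, hydrogenation and organomagnesium reagents.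

Step 2
Reactants: 2 (S)-3-(tert-butyldimethylsilyloxy)but-1-yne; 3 1,12-dibromododecane
Product: 5 (S)-16-bromo-2-(tert-butyldimethylsilyloxy)hexadec-3-yne, via lithium acetylide 4 (not isolated)
Conditions: n-BuLi (0.98 equiv), THF, −78 °C; cannulated slowly into 3 (3 equiv), THF/DMPU, 0 °C → rt
Reagents that add atoms: none
Why: SN2 alkylation of a lithium acetylide by a primary bromide in THF/DMPU is standard, slow inverse addition into a threefold excess of the symmetrical dibromide should suppress the second alkylation (surplus 3 is recovered on chromatography), and a slight deficit of base leaves the propargylic C–H at the stereocentre alone.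

Step 3
Reactants: 5 (S)-16-bromo-2-(tert-butyldimethylsilyloxy)hexadec-3-yne
Product: 6 (S)-16-bromo-2-(tert-butyldimethylsilyloxy)hexadecane
Conditions: H2 (1 atm), 5% Rh/Al2O3, EtOAc, rt
Reagents that add atoms: none
Why: Heterogeneous catalytic hydrogenation of the alkyne to the alkane; rhodium on alumina in a neutral, aprotic solvent is preferred to palladium because it has little tendency to hydrogenolyse the propargylic or allylic C–O bond and the primary C–Br bond or to shift the intermediate alkene towards C2, so the stereocentre keeps its arrangement and its S descriptor (O > CH2 > CH3).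

Step 4
Reactants: 6 (S)-16-bromo-2-(tert-butyldimethylsilyloxy)hexadecane
Product: 7 [(15S)-15-(tert-butyldimethylsilyloxy)hexadecyl]magnesium bromide
Conditions: Mg turnings (excess, crystal of I2), Et2O, slow addition at gentle reflux; solution titrated and used at once
Reagents that add atoms: magnesium, [Mg]
Why: Grignard reagent formation by insertion of magnesium into the primary C–Br bond; slow addition of dilute 6 to excess metal should keep Wurtz coupling low, the silyl ether is inert, and titration fixes the stoichiometry of the next step.

Step 5
Reactants: 7 [(15S)-15-(tert-butyldimethylsilyloxy)hexadecyl]magnesium bromide; 8 but-2-yn-1-ol; 9 carbon dioxide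
Product: 14 4-[(15S)-15-(tert-butyldimethylsilyloxy)hexadecyl]-3-methylfuran-2(5H)-one, via bromomagnesium alkoxide 10 (not isolated), via oxamagnesacycle 11 (not isolated), via magnesium carboxylate 12 (not isolated), via Z-hydroxy acid 13 (not isolated)
Conditions: 8 (1.5 equiv), MeMgBr (1.5 equiv), Et2O, 0 °C; CuI (10 mol %), then 7 (1.0 equiv, Et2O), 0 °C → rt → gentle reflux; dry CO2 (gas), −20 °C → rt; 1 M HCl, 0 °C → rt
Reagents that add atoms: carbon dioxide 9, O=C=O (already listed among the reactants)
Why: MeMgBr first converts 8 into alkoxide 10, so none of 7 is wasted on the O–H bond, and the alkylcopper species formed from catalytic CuI and 7 then adds across the triple bond of 10 in a net anti sense, putting the C16 chain on the alkyne carbon next to CH2O and magnesium on the methyl-bearing carbon within the five-membered 1-oxa-2-magnesacyclopent-3-ene 11. The vinyl C–Mg bond of 11 is then carboxylated by CO2 without change of the double-bond geometry to give 12, and acidification releases Z-hydroxy acid 13, in which CH2OH and CO2H sit on the same side. Ring closure to the furanone is a spontaneous 5-exo-trig lactonisation, the C5 hydroxyl adding to the C2 carboxyl carbon and water leaving. The closest known reaction type is the copper-catalysed anti-carbomagnesiation of propargylic alcohols by Grignard reagents with electrophilic trapping of the cyclic vinylmagnesium, carbon dioxide being an established trap that leads to 3,4-disubstituted butenolides. No stereocentre is created; what must be controlled is where the chain lands (the alkyne carbon nearer oxygen) and on which side magnesium ends up (opposite to the chain), and the propargylic O–Mg tether decides both, because only this mode of addition ends in the stable five-membered chelate. Using 7 as the limiting partner against an excess of cheap 10 spares the valuable chain, and the remote silyl ether does not react with organomagnesium or organocopper species.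

Step 6
Reactants: 14 4-[(15S)-15-(tert-butyldimethylsilyloxy)hexadecyl]-3-methylfuran-2(5H)-one
Product: 16 (2S)-16-(4-methyl-5-oxo-2,5-dihydrofuran-3-yl)hexadecan-2-yl acetate, via hydroxy butenolide 15 (not isolated)
Conditions: HCl (cat., methanolic), MeOH/CH2Cl2 1:1, rt; evaporate; Ac2O, pyridine, DMAP (cat.), CH2Cl2, 0 °C → rt
Reagents that add atoms: acetic anhydride, CC(=O)OC(C)=O
Why: Acid-catalysed methanolysis of the secondary silyl ether avoids basic fluoride and thus deprotonation at C5 of the butenolide, all by-products are volatile so that crude 15 can be O-acetylated in the same flask under DMAP catalysis, and since only O–Si and O–H bonds are broken the S centre is retained.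

Compound list
1 | (S)-but-3-yn-2-ol | C[C@H](O)C#C | starting material
2 | (S)-3-(tert-butyldimethylsilyloxy)but-1-yne | C[C@H](O[Si](C)(C)C(C)(C)C)C#C | intermediate
3 | 1,12-dibromododecane | BrCCCCCCCCCCCCBr | starting material
4 | [(3S)-3-(tert-butyldimethylsilyloxy)but-1-yn-1-yl]lithium | C[C@H](O[Si](C)(C)C(C)(C)C)C#C[Li] | intermediate
5 | (S)-16-bromo-2-(tert-butyldimethylsilyloxy)hexadec-3-yne | C[C@H](O[Si](C)(C)C(C)(C)C)C#CCCCCCCCCCCCCBr | intermediate
6 | (S)-16-bromo-2-(tert-butyldimethylsilyloxy)hexadecane | C[C@H](O[Si](C)(C)C(C)(C)C)CCCCCCCCCCCCCCBr | intermediate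
7 | [(15S)-15-(tert-butyldimethylsilyloxy)hexadecyl]magnesium bromide | C[C@H](O[Si](C)(C)C(C)(C)C)CCCCCCCCCCCCCC[Mg]Br | intermediate
8 | but-2-yn-1-ol | CC#CCO | starting material
9 | carbon dioxide | O=C=O | starting material
10 | bromomagnesium but-2-yn-1-oxide | CC#CCO[Mg]Br | intermediate
11 | 3-methyl-4-[(15S)-15-(tert-butyldimethylsilyloxy)hexadecyl]-1-oxa-2-magnesacyclopent-3-ene (Mg bonded to the methyl-bearing vinyl carbon and to the alkoxide oxygen) | C[C@H](O[Si](C)(C)C(C)(C)C)CCCCCCCCCCCCCCC1=C(C)[Mg]OC1 | intermediate
12 | cyclic magnesium carboxylate–alkoxide of acid 13 | C[C@H](O[Si](C)(C)C(C)(C)C)CCCCCCCCCCCCCCC1=C(C)C(=O)O[Mg]OC1 | intermediate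
13 | (2Z,18S)-18-(tert-butyldimethylsilyloxy)-3-(hydroxymethyl)-2-methylnonadec-2-enoic acid | OC/C(CCCCCCCCCCCCCC[C@H](C)O[Si](C)(C)C(C)(C)C)=C(/C)C(=O)O | intermediate
14 | 4-[(15S)-15-(tert-butyldimethylsilyloxy)hexadecyl]-3-methylfuran-2(5H)-one | C[C@H](O[Si](C)(C)C(C)(C)C)CCCCCCCCCCCCCCC1=C(C)C(=O)OC1 | intermediate
15 | 4-[(15S)-15-hydroxyhexadecyl]-3-methylfuran-2(5H)-one | C[C@H](O)CCCCCCCCCCCCCCC1=C(C)C(=O)OC1 | intermediate
16 | (2S)-16-(4-methyl-5-oxo-2,5-dihydrofuran-3-yl)hexadecan-2-yl acetate (CNP0377863.1) | CC(=O)O[C@@H](C)CCCCCCCCCCCCCCC1=C(C)C(=O)OC1 | target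

Total step count: 6
Longest linear sequence: 6 (1 → 2 → 5 → 6 → 7 → 14 → 16; compounds 3, 8 and 9 are bought)

Steps most likely to fail

Step 5. A primary alkyl Grignard reagent may add only slowly or incompletely across the internal alkynoxide. The unreacted reagent would then be protonated or carboxylated directly, and some regiocontrol could be lost. The fallback sets out from 7 and comes back at 14. It joins the chain to a preformed ring instead of building the ring around it. Commercial 4-hydroxy-3-methylfuran-2(5H)-one (CC1=C(O)COC1=O) is O-sulfonylated (Tf2O, i-Pr2NEt, CH2Cl2, −78 °C) to 4-methyl-5-oxo-2,5-dihydrofuran-3-yl trifluoromethanesulfonate F1. Compound 7 is then coupled at C4 by an iron-catalysed Kumada-type alkyl–alkenyl cross-coupling (Fe(acac)3 cat., THF/NMP, −30 °C). This process should outrun attack at the lactone carbonyl and should deliver 14 directly.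

Step 2. The dibromide may be alkylated at both ends, the acetylide may act as a base and cause elimination, and the product may be hard to separate from the surplus electrophile. The fallback sets out from 2 and comes back at 5. It replaces the statistical reaction by a differentiated C12 unit.
- Commercial 12-bromododecan-1-ol (OCCCCCCCCCCCCBr) is masked with 3,4-dihydro-2H-pyran (PPTS, CH2Cl2) as 2-[(12-bromododecyl)oxy]oxane F2.
- Acetylide 4, generated from 2 as before, is alkylated with one equivalent of it (THF/DMPU). This gives tert-butyl(dimethyl){[(2S)-16-(oxan-2-yloxy)hexadec-3-yn-2-yl]oxy}silane F3, epimeric at the acetal carbon.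
- Acetal ethanolysis (PPTS, EtOH, 50 °C), which spares the secondary silyl ether, gives (15S)-15-(tert-butyldimethylsilyloxy)hexadec-13-yn-1-ol F4.
- An Appel reaction (CBr4, PPh3, CH2Cl2, 0 °C) then gives 5.

Step 4. On a small scale the insertion may be slow to initiate, and Wurtz homocoupling or adventitious quenching may lower the titre on which step 5 depends. The fallback sets out from 6 and comes back at 7. It reaches the organomagnesium by exchange and transmetalation instead of direct insertion.
- A Finkelstein reaction (NaI, acetone, reflux) gives (S)-2-(tert-butyldimethylsilyloxy)-16-iodohexadecane F5.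
- Lithium–iodine exchange (t-BuLi, 2 equiv, pentane/Et2O, −78 °C) gives [(15S)-15-(tert-butyldimethylsilyloxy)hexadecyl]lithium F6.
- Addition of MgBr2·OEt2 (−78 °C → 0 °C) gives 7 in ether.

Further compounds
F1 | step 5 | 4-methyl-5-oxo-2,5-dihydrofuran-3-yl trifluoromethanesulfonate | CC1=C(OS(=O)(=O)C(F)(F)F)COC1=O
F2 | step 2 | 2-[(12-bromododecyl)oxy]oxane (racemic acetal) | BrCCCCCCCCCCCCOC1CCCCO1
F3 | step 2 | tert-butyl(dimethyl){[(2S)-16-(oxan-2-yloxy)hexadec-3-yn-2-yl]oxy}silane (epimers at the acetal carbon) | C[C@H](O[Si](C)(C)C(C)(C)C)C#CCCCCCCCCCCCCOC1CCCCO1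
F4 | step 2 | (15S)-15-(tert-butyldimethylsilyloxy)hexadec-13-yn-1-ol | C[C@H](O[Si](C)(C)C(C)(C)C)C#CCCCCCCCCCCCCO
F5 | step 4 | (S)-2-(tert-butyldimethylsilyloxy)-16-iodohexadecane | C[C@H](O[Si](C)(C)C(C)(C)C)CCCCCCCCCCCCCCI
F6 | step 4 | [(15S)-15-(tert-butyldimethylsilyloxy)hexadecyl]lithium | C[C@H](O[Si](C)(C)C(C)(C)C)CCCCCCCCCCCCCC[Li]
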